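## Analysis of the target

1. Target 9 (C15H14Br2O6) is a diarylmethane. Two benzene rings are joined by one methylene carbon, C7′, and there is no further ring and no chain.
2. Ring A is pentasubstituted, with CH2OH at C1, the bridge at C2, OH at C3, OMe at C4, OH at C5 and its only hydrogen at C6. Ring B carries the bridge at C1′, Br at C2′ and C3′, OH at C4′ and C5′, and H at C6′.
3. There is no stereocentre and no hindered axis, so nothing has to be set or related. The whole problem is chemo- and regioselectivity among groups that look alike.
4. Five free hydroxyls stand beside a single methyl ether at O4. This ether lies between two oxygens and is the kind that Lewis acids cleave first, so no route may end with a general ether cleavage.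
5. The two aryl C–Br bonds do not tolerate Pd(0), halogen–metal exchange or hydrogenolysis. They also cannot be added late, because C6–H of ring A (ortho to O5, para to O3) is far more nucleophilic than any position of ring B.
6. The carbinol at C1 is a 4-methoxybenzyl-type alcohol that ionises in acid, and both the catechol and the 2-methoxyresorcinol unit are air-sensitive in base.
7. The route rests on one feature. O4′–H is para to C1′, so ring B together with C7′ is a latent p-quinone methide; C2 of ring A is ortho to O3 and para to O5, while O3 and O5 are both meta to C1. Ring A is therefore a strong carbon nucleophile that cannot form a quinone methide of its own.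
8. Cutting C7′–C2 also restores a mirror plane through C1 and C4 of ring A, which makes C2 and C6 equivalent. This matches the presumed biosynthesis, in which two free benzyl alcohol monomers are joined.

## Retrosynthetic reasoning

**C7′–C2 (9 to 8 + 7).** The bond C7′–C2 of 9 is cut first, and it is cut between the unprotected halves, the p-quinone methide 8 and the benzyl alcohol 7.
- It is preferred to C7′–C1′ because the polarity fits on both sides. C7′ is the electrophilic end of a vinylogous carbonyl group whose oxygen is O4′, and C2 is the position of 7 that both hydroxyls activate.
- The last step then forms the only skeletal bond that is not already present in a commercial ring.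
- It needs no protecting group on any of the six oxygens, and it leaves O4–CH3 and both C–Br bonds untouched.
- It starts from a symmetric nucleophile, so no regiochemical question remains.
- The forward reaction has three tasks: keep 7 from ionising at its own carbinol, end in C-attack rather than O-attack, and stop after one benzylation.

**8 to 5.** Compound 8 cannot be stored. It is traced back to its hydrobromide, the benzyl bromide 5. Removal of the O4′ proton and departure of bromide (1,6-elimination) set 8 free in a buffered medium. A bromide rather than a hydroxyl as leaving group lets the union run without acid, and the chemoselectivity between the two benzylic positions depends on this.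

**5 to 3.** Two bonds of 5 are traced back at once: C7′–Br to C7′–OH, and O5′–H to O5′–CH3. One treatment with a Lewis-acidic boron halide achieves both by way of 4. This ether cleavage must come before the union, because it would not spare O4–CH3 of 9.

**3 to 2 to 1.** Hydride reduction links 3 to the aldehyde 2. The C2′–Br bond of 2 is cut next. In 1 the position para to the methoxy group is the only one that is both activated and unhindered, and the formyl group deactivates the ring enough for the reaction to stop there. The methyl ether thus serves as a directing group before it is removed. Commercial 1 already holds the C3′ bromine, ortho to the free hydroxyl.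

**7 to 6.** The carbinol carbon of 7 is traced back to the ester of commercial 6, which already carries O4–CH3 between two free hydroxyls. The differentiation of the three ring A oxygens is bought, not made.

## Alternatives that were turned down

**Alternative 1:** the textbook route, which forms the same methylene–ring A bond in the cationic manifold between fully O-methylated partners.
- Forward key step: (2,3-dibromo-4,5-dimethoxyphenyl)methanol A1 would be ionised by a strong Lewis acid and would alkylate methyl 3,4,5-trimethoxybenzoate A2 to the pentamethyl ether A3. Ester reduction and a general ether cleavage would follow.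
- The end game fails. Four of the five aryl methyl ethers would have to fall and the fifth, at O4, would have to stay. This central ether of a 1,2,3-trioxygenated array is twisted out of the ring plane and flanked by two chelating oxygens, so it is the first and not the last to be cleaved.
- The same reagent would turn the C1 carbinol into a benzylic halide.
- C2 of A2 is deactivated by the ester and lies between two substituents.
- Orthogonal protection of O3, O5, O4′ and O5′ would repair this only at the price of at least four more steps, all spent on groups that the target does not hold.

**Alternative 2:** carbanion plus carbonyl at the same bond.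
- Forward key step: bromine–lithium exchange on the protected ring A bromide A4 and addition to the protected aldehyde A5 would give the racemic diarylcarbinol A6. Ionic deoxygenation and deprotection would follow. A Suzuki–Miyaura benzyl–aryl coupling is the catalytic variant.
- The aryllithium from A4 meets two aryl C–Br bonds in A5, one of them ortho to the formyl group. Halogen–metal exchange between the partners can compete with the addition, and Pd(0) in the catalytic variant would insert into the same bonds.
- The silane/acid conditions that remove the carbinol hydroxyl of A6 also strip acetal protecting groups and ionise the 4-methoxybenzyl-type position at C1. Two benzylic C–O bonds would then compete for hydride.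
- A4 alone needs a bromination, two kinds of protection and a reduction. The route would exceed ten steps for one C–C bond, and it creates a stereocentre only to destroy it.

**Alternative 3:** reversed polarity. C7′–C1′ is cut and C7′ is brought in as a one-carbon unit on ring A, so that three components are joined in all.
- Forward key step: Mannich aminomethylation of 7 at C2 would give A7. Thermal loss of the amine would give the o-quinone methide A8 (carbonyl at C3), to be captured by 3,4-dibromobenzene-1,2-diol A9 para to one of its hydroxyls.
- The roles are mismatched. A9 carries two bromines and would be the weakest carbon nucleophile in the flask, weaker than C6 of A7, so self-condensation of ring A units should win.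
- A9 offers two free positions, and only one of them leads to 9. The advantage of symmetry is lost.
- A9 is not a stock chemical, and its substitution pattern runs against the directing effects of catechol.

Key step: step 5

Remark on the chemistry: the target SMILES holds no stereocentre and no hindered axis, so the compound is achiral and the request for a single enantiomer needs no measure in the route.

## Route

Step 1
Reactants: 1 5-bromovanillin (3-bromo-4-hydroxy-5-methoxybenzaldehyde)
Product: 2 2,3-dibromo-4-hydroxy-5-methoxybenzaldehyde (5,6-dibromovanillin)
Conditions: Br2 (1.2 equiv), Fe powder (5 mol %), AcOH, rt → 50 °C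
Reagents that add atoms: bromine, BrBr
Why: Electrophilic aromatic bromination; of the two free positions of 1, the one para to the methoxy group is activated and unhindered, whereas the other lies between formyl and methoxy. The formyl group and two bromines deactivate 2 against a third substitution.

Step 2
Reactants: 2 2,3-dibromo-4-hydroxy-5-methoxybenzaldehyde
Product: 3 2,3-dibromo-4-hydroxy-5-methoxybenzyl alcohol
Conditions: NaBH4 (1.2 equiv), THF–H2O (4:1), 0 °C; sat. aq NH4Cl
Reagents that add atoms: none
Why: Borohydride reduction of an aryl aldehyde of the vanillin type; aryl bromides and the methyl ether are inert. Low temperature and a near-neutral quench keep the 4-hydroxybenzyl alcohol from ionising.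

Step 3
Reactants: 3 2,3-dibromo-4-hydroxy-5-methoxybenzyl alcohol
Product: 5 3,4-dibromo-5-(bromomethyl)benzene-1,2-diol, via the cyclic bromoboronate 4 (not isolated)
Conditions: BBr3 (3.5 equiv), CH2Cl2, −78 °C → rt; ice–water, fast extraction (Et2O), concentration below 25 °C, used crude
Reagents that add atoms: boron tribromide, BrB(Br)Br
Why: Boron tribromide cleaves the aryl methyl ether next to the free hydroxyl through the cyclic bromoboronate 4 and at the same time replaces the activated benzylic hydroxyl by bromide, both standard reactions of this reagent; brief cold hydrolysis frees the catechol. The aryl C–Br bonds are inert, and the ring, deactivated by two bromines and by the O–B bonds, should not be alkylated by its own benzylic position.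

Step 4
Reactants: 6 methyl 3,5-dihydroxy-4-methoxybenzoate
Product: 7 3,5-dihydroxy-4-methoxybenzyl alcohol
Conditions: LiAlH4 (3 equiv), THF, 0 → 50 °C; aq Rochelle salt, pH 6, exhaustive EtOAc extraction
Reagents that add atoms: none
Why: Ester reduction with lithium aluminium hydride; two hydrides are spent on the phenols, hence the excess and the gentle warming. The aryl methyl ether is inert, and a work-up at pH 6 avoids ionisation of the product carbinol.

Step 5
Reactants: 5 3,4-dibromo-5-(bromomethyl)benzene-1,2-diol; 7 3,5-dihydroxy-4-methoxybenzyl alcohol (3 equiv)
Product: 9 4-[(2,3-dibromo-4,5-dihydroxyphenyl)methyl]-5-(hydroxymethyl)-2-methoxybenzene-1,3-diol (target), via the p-quinone methide 8 (not isolated)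
Conditions: NaHCO3 (1.5 equiv), degassed HFIP–H2O (9:1), Ar, 0 → 40 °C, 5 in a little MeCN added over 2 h; NaH2PO4 to pH 5, EtOAc; Sephadex LH-20 or RP-18, excess 7 recovered
Reagents that add atoms: none
Why: Bicarbonate removes the proton of O4′–H, the hydroxyl para to the bromomethyl carbon, and bromide leaves by 1,6-elimination to give the p-quinone methide 8, which HFIP activates by hydrogen bonding to its carbonyl oxygen. C2 of 7, ortho to O3 and para to O5, adds to the exocyclic methylene carbon (1,6-conjugate addition of Friedel–Crafts type), and proton loss rearomatises both rings, which makes the C–C bond irreversible. The closest known reaction types are the capture of p-quinone methides generated in situ by electron-rich phenols and the base-catalysed resole condensation of 4-hydroxybenzyl alcohols with phenols. No ring is closed and no stereocentre is formed. Chemoselectivity between the two benzylic positions follows from the substrates: only 5 has a hydroxyl para to its benzylic carbon, whereas in 7 both hydroxyls are meta to the carbinol carbon and the para oxygen is blocked as methyl ether, so 7 cannot form a quinone methide and, in the buffered medium, should not ionise. Regioselectivity follows from symmetry: C2 and C6 of 7 are equivalent and are the only positions activated by both hydroxyls, so a single constitution can result. Adducts of 8 with phenolic or alcoholic hydroxyls, water or HFIP keep the para hydroxyl and revert to 8, so the mixture should drain into the C-adduct, helped by the hydrogen-bonding solvent, which shields the phenolic oxygens. Slow addition of 5 to three equivalents of 7 holds down attack of ring B on 8 and a second benzylation at C6.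

## Compound list

1 | 5-bromovanillin (3-bromo-4-hydroxy-5-methoxybenzaldehyde) | COc1cc(C=O)cc(Br)c1O | starting material
2 | 2,3-dibromo-4-hydroxy-5-methoxybenzaldehyde | COc1cc(C=O)c(Br)c(Br)c1O | intermediate
3 | 2,3-dibromo-4-hydroxy-5-methoxybenzyl alcohol | COc1cc(CO)c(Br)c(Br)c1O | intermediate
4 | 2,4,5-tribromo-6-(bromomethyl)-1,3,2-benzodioxaborole | BrCc1cc2OB(Br)Oc2c(Br)c1Br | intermediate
5 | 3,4-dibromo-5-(bromomethyl)benzene-1,2-diol | BrCc1cc(O)c(O)c(Br)c1Br | intermediate
6 | methyl 3,5-dihydroxy-4-methoxybenzoate | COC(=O)c1cc(O)c(OC)c(O)c1 | starting material
7 | 3,5-dihydroxy-4-methoxybenzyl alcohol | COc1c(O)cc(CO)cc1O | intermediate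
8 | 2,3-dibromo-6-hydroxy-4-methylidenecyclohexa-2,5-dien-1-one | C=C1C=C(O)C(=O)C(Br)=C1Br | intermediate
9 | 4-[(2,3-dibromo-4,5-dihydroxyphenyl)methyl]-5-(hydroxymethyl)-2-methoxybenzene-1,3-diol | COc1c(O)cc(CO)c(Cc2cc(O)c(O)c(Br)c2Br)c1O | target

## Step count and least certain steps

Total: 5 steps. The route is convergent, and the longest linear sequence is 4 steps (steps 1, 2, 3 and 5).

**Step 5 (key step).**
- What may go wrong: 8 may be consumed by oxygen nucleophiles and by ring B of a second molecule faster than by C2 of 7, which would lead to oligomerisation. A second benzylation at C6 is possible. The C1 carbinol could ionise if the buffer lags behind the acid that is released. Both polyphenols may autoxidise.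
- Why: 8 is unsubstituted at its methylene carbon and therefore very reactive, and the product keeps one nucleophilic position.
- Fallback: ring A is carried at the ester oxidation level, where it holds no ionisable carbinol and tolerates acid. The fallback sets out from 5 and 6. Friedel–Crafts benzylation (6 in excess, cat. TfOH, HFIP, 50 °C) should give methyl 2-(2,3-dibromo-4,5-dihydroxybenzyl)-3,5-dihydroxy-4-methoxybenzoate F1. Reduction with DIBAL-H (8 equiv, THF, −20 °C → rt), which leaves aryl bromides alone, brings the route back at 9.

**Step 3.**
- What may go wrong: the benzylic bromide may be lost by hydrolysis during the aqueous quench, or by self-alkylation on concentration.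
- Why: the para hydroxyl makes this position ionise with ease.
- Fallback: the two tasks are separated and a hydroxyl is used as leaving group. The fallback sets out from 2. Ether cleavage at the aldehyde stage (BBr3, CH2Cl2) should give 2,3-dibromo-4,5-dihydroxybenzaldehyde F2. Reduction with NaBH4 should give 2,3-dibromo-4,5-dihydroxybenzyl alcohol F3, which can be stored. F3 is dehydrated in the flask of step 5 (same buffered HFIP–H2O medium, 60 °C), so the route is rejoined at 8.

**Step 1.**
- What may go wrong: ipso attack at the carbon para to the free hydroxyl with loss of the formyl group, or stalling of the substitution.
- Why: the free hydroxyl activates the ipso position, and the ring already carries a formyl group and one bromine.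
- Fallback: the directing logic is changed by masking the hydroxyl. The fallback sets out from 1. Acetylation (Ac2O, pyridine) should give 2-bromo-4-formyl-6-methoxyphenyl acetate F4, in which the methoxy group is the only strong donor and ipso attack is shut off. Bromination (Br2, Fe, AcOH, 60 °C) should give 2,3-dibromo-4-formyl-6-methoxyphenyl acetate F5. Mild hydrolysis (aq LiOH, then acid) brings the route back at 2.

**Step 4.**
- What may go wrong: the reduction may stall when aluminium phenoxides precipitate, and the very polar, acid-sensitive product may be lost in the aqueous work-up.
- Fallback: an electrophilic hydride is used and the aqueous work-up is dropped. The fallback sets out from 6. Saponification (aq LiOH, then acid) should give 3,5-dihydroxy-4-methoxybenzoic acid F6. Reduction with BH3·THF, followed by repeated co-evaporation with methanol to remove boron as its volatile ester, brings the route back at 7.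

## Further compounds

F1 | step 5 | methyl 2-(2,3-dibromo-4,5-dihydroxybenzyl)-3,5-dihydroxy-4-methoxybenzoate | COC(=O)c1cc(O)c(OC)c(O)c1Cc1cc(O)c(O)c(Br)c1Br
F2 | step 3 | 2,3-dibromo-4,5-dihydroxybenzaldehyde | O=Cc1cc(O)c(O)c(Br)c1Br
F3 | step 3 | 2,3-dibromo-4,5-dihydroxybenzyl alcohol | OCc1cc(O)c(O)c(Br)c1Br
F4 | step 1 | 2-bromo-4-formyl-6-methoxyphenyl acetate | COc1cc(C=O)cc(Br)c1OC(C)=O
F5 | step 1 | 2,3-dibromo-4-formyl-6-methoxyphenyl acetate | COc1cc(C=O)c(Br)c(Br)c1OC(C)=O
F6 | step 4 | 3,5-dihydroxy-4-methoxybenzoic acid | COc1c(O)cc(C(=O)O)cc1O
A1 | alternative 1 | (2,3-dibromo-4,5-dimethoxyphenyl)methanol | COc1cc(CO)c(Br)c(Br)c1OC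
A2 | alternative 1 | methyl 3,4,5-trimethoxybenzoate | COC(=O)c1cc(OC)c(OC)c(OC)c1
A3 | alternative 1 | methyl 2-(2,3-dibromo-4,5-dimethoxybenzyl)-3,4,5-trimethoxybenzoate | COC(=O)c1cc(OC)c(OC)c(OC)c1Cc1cc(OC)c(OC)c(Br)c1Br
A4 | alternative 2 | tert-butyl{[2-bromo-4-methoxy-3,5-bis(methoxymethoxy)phenyl]methoxy}dimethylsilane | COCOc1cc(CO[Si](C)(C)C(C)(C)C)c(Br)c(OCOC)c1OC
A5 | alternative 2 | 2,3-dibromo-4,5-bis(methoxymethoxy)benzaldehyde | COCOc1cc(C=O)c(Br)c(Br)c1OCOC
A6 | alternative 2 | racemic protected diarylcarbinol from A4 and A5 | COCOc1cc(CO[Si](C)(C)C(C)(C)C)c(C(O)c2cc(OCOC)c(OCOC)c(Br)c2Br)c(OCOC)c1OC
A7 | alternative 3 | 4-[(dimethylamino)methyl]-5-(hydroxymethyl)-2-methoxybenzene-1,3-diol | COc1c(O)cc(CO)c(CN(C)C)c1O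
A8 | alternative 3 | 3-hydroxy-5-(hydroxymethyl)-2-methoxy-6-methylidenecyclohexa-2,4-dien-1-one | C=C1C(CO)=CC(O)=C(OC)C1=O
A9 | alternative 3 | 3,4-dibromobenzene-1,2-diol | Oc1ccc(Br)c(Br)c1O
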